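**Strategy**

Ring A is disconnected at C8–C8a and C4a–C5, so that ring C, already carrying the C2 aryl stereocenter, acts as the two-carbon partner. The route exploits the fact that C5, C6 and C7 bear contiguous oxygens and C8 a hydrogen, the pattern of a 1,2,3-trioxygenated butadiene, while C4a=C8a is the enone double bond of a 2-aryl-2,3-dihydropyran-4-one. One Diels–Alder/aromatization operation builds ring A with every oxygen in place and delivers the 5-hydroxyflavanone. Its precursors are the enantiopure (S)-5-bromo-2-aryl-dihydropyranone, made by an asymmetric hetero-Diels–Alder reaction, and 1,2,3-trimethoxy-1-(trimethylsilyloxy)butadiene. A final O-methylation of the 5-hydroxyl completes the target.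

Key step: step 6

Assumption: the titanium catalyst from (S)-BINOL is taken to attack the aldehyde face that leads to (S)-4, by analogy with its additions to benzaldehyde; the sense is to be checked on 4 and (R)-BINOL used if it proves opposite.

**Route**

Step 1
Reactants: 1 3,4-dimethoxybenzaldehyde; 2 (E)-1-methoxy-3-(trimethylsilyloxy)buta-1,3-diene
Product: 4 (S)-2-(3,4-dimethoxyphenyl)-2,3-dihydro-4H-pyran-4-one, via silyl aldol adduct 3 (not isolated)
Conditions: (S)-BINOL (20 mol%), Ti(OiPr)4 (10 mol%), 4 Å MS, Et2O, −20 °C; then TFA, CH2Cl2, 0 °C
Reagents that add atoms: none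
Why: Asymmetric hetero-Diels–Alder reaction run as a Mukaiyama aldol addition, in which the chiral BINOL–titanium Lewis acid shields one face of the bound aldehyde and so sets C2 as (S), followed by TFA-mediated oxa-Michael ring closure with loss of methanol.

Step 2
Reactants: 4 (S)-2-(3,4-dimethoxyphenyl)-2,3-dihydro-4H-pyran-4-one
Product: 5 (S)-5-bromo-2-(3,4-dimethoxyphenyl)-2,3-dihydro-4H-pyran-4-one
Conditions: NBS (1.05 equiv), CH2Cl2, 0 °C, dark
Reagents that add atoms: N-bromosuccinimide, O=C1CCC(=O)N1Br
Why: Electrophilic alpha-bromination of a vinylogous ester, whose enol ether carbon C5 is the most nucleophilic site and re-forms the enone by loss of H5, while the dimethoxyphenyl ring should react far more slowly in CH2Cl2 without acid and C2 is not involved.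

Step 3
Reactants: 6 methyl methoxyacetate
Product: 7 methyl 2-methoxy-3-oxobutanoate (racemic)
Conditions: LiN(iPr)2 (2.1 equiv), 6 (2.1 equiv), THF, −78 °C; AcCl (1.0 equiv), −78 → 0 °C; aq NH4Cl
Reagents that add atoms: acetyl chloride, CC(=O)Cl
Why: Crossed Claisen acylation of a preformed lithium ester enolate with an acid chloride, in which the second equivalent of enolate deprotonates the more acidic beta-keto ester as it forms and so prevents double acylation.

Step 4
Reactants: 7 methyl 2-methoxy-3-oxobutanoate
Product: 9 methyl 2,3-dimethoxybut-2-enoate (E/Z mixture), via dimethyl ketal 8 (not isolated)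
Conditions: HC(OMe)3 (3 equiv), p-TsOH (cat.), 25 → 110 °C, distil off HCO2Me/MeOH
Reagents that add atoms: trimethyl orthoformate, COC(OC)OC
Why: Acid-catalysed ketalization with an orthoformate followed by elimination of methanol, the standard conversion of beta-keto esters into beta-methoxy enoates; both alkene geometries and any deconjugated isomer give the same dienolate in step 5.

Step 5
Reactants: 9 methyl 2,3-dimethoxybut-2-enoate
Product: 10 1,2,3-trimethoxy-1-(trimethylsilyloxy)buta-1,3-diene (either geometry at C1=C2)
Conditions: LiN(iPr)2 (1.1 equiv), THF, −78 °C; TMSCl (1.2 equiv), −78 → 0 °C; pentane, filter, distil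
Reagents that add atoms: chlorotrimethylsilane, C[Si](C)(C)Cl
Why: Kinetic gamma-deprotonation of a beta-methoxy enoate to the lithium dienolate and O-silylation, the established preparation of 1-methoxy-1-silyloxy-1,3-dienes; the ketene acetal geometry is irrelevant because that carbon becomes an sp2 ring atom.

Step 6
Reactants: 5 (S)-5-bromo-2-(3,4-dimethoxyphenyl)-2,3-dihydro-4H-pyran-4-one; 10 1,2,3-trimethoxy-1-(trimethylsilyloxy)buta-1,3-diene
Product: 13 (2S)-5-hydroxy-6,7,3',4'-tetramethoxyflavanone, via cycloadduct 11 (not isolated), via bromodione 12 (not isolated)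
Conditions: 10 (3 equiv), toluene, 100 °C, sealed tube; then AcOH/NaOAc buffer, THF/H2O, 25 °C
Reagents that add atoms: none
Why: Proposed new method: the reaction is a normal-demand, probably asynchronous (4+2) cycloaddition in which the unsubstituted CH2 terminus of diene 10, the carbon with the largest HOMO coefficient, bonds to the oxygen-bearing beta carbon of bromoenone 5 (C8–C8a) and the ketene acetal carbon bonds to the brominated alpha carbon (C4a–C5), giving the cis-fused adduct 11. The closest known reaction type is the cycloaddition–aromatization of 1-methoxy-1-silyloxydienes with haloquinones and of siloxydienes with 3-acceptor-substituted chromones; a 5-bromo-2,3-dihydropyran-4-one has not served as the two-carbon partner, hence the label. Ring A closes as a six-membered carbocycle in an intermolecular (4+2) mode, four carbons from the diene and the C4a=C8a pair from ring C. The buffer then cleaves the silyl methyl ketal to the C5 ketone (bromodione 12), whose dienol is a dihydroarene that should lose HBr across C4a–C8a, acetate taking H8a, with aromatization and the hydrogen bond from the new 5-OH to the C4 carbonyl as driving force. The transient centers at C4a, C5 and C8a are erased and no new stereocenter remains, while C2 is untouched because the medium is neither strongly basic nor Lewis acidic. The selectivity needed is the regiochemistry, which is secured by the match between the nucleophilic diene terminus and the beta carbon of the vinylogous ester and reinforced by the bromine, known in haloquinones to direct the ketene acetal carbon to the halogenated carbon.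

Step 7
Reactants: 13 (2S)-5-hydroxy-6,7,3',4'-tetramethoxyflavanone
Product: 14 (2S)-5,6,7,3',4'-pentamethoxyflavanone
Conditions: MeI (10 equiv), Ag2O (3 equiv), CHCl3, 40 °C, dark
Reagents that add atoms: iodomethane, CI
Why: Williamson-type O-methylation of the chelated phenol promoted by Ag2O, which assists iodide departure as a heterogeneous weak base and avoids the soluble bases that open 5-oxygenated flavanones to chalcones and would racemize C2.

**Compound list**

1 | 3,4-dimethoxybenzaldehyde | COc1ccc(C=O)cc1OC | starting material
2 | (E)-1-methoxy-3-(trimethylsilyloxy)buta-1,3-diene | CO/C=C/C(=C)O[Si](C)(C)C | starting material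
3 | (S,E)-5-(3,4-dimethoxyphenyl)-1-methoxy-5-(trimethylsilyloxy)pent-1-en-3-one | CO/C=C/C(=O)C[C@H](O[Si](C)(C)C)c1ccc(OC)c(OC)c1 | intermediate (not isolated)
4 | (S)-2-(3,4-dimethoxyphenyl)-2,3-dihydro-4H-pyran-4-one | COc1ccc([C@@H]2CC(=O)C=CO2)cc1OC | intermediate
5 | (S)-5-bromo-2-(3,4-dimethoxyphenyl)-2,3-dihydro-4H-pyran-4-one | COc1ccc([C@@H]2CC(=O)C(Br)=CO2)cc1OC | intermediate
6 | methyl methoxyacetate | COCC(=O)OC | starting material
7 | methyl 2-methoxy-3-oxobutanoate (racemic) | COC(C(C)=O)C(=O)OC | intermediate
8 | methyl 2,3,3-trimethoxybutanoate (racemic) | COC(C(=O)OC)C(C)(OC)OC | intermediate (not isolated)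
9 | methyl 2,3-dimethoxybut-2-enoate (E/Z mixture) | COC(=O)C(OC)=C(C)OC | intermediate
10 | 1,2,3-trimethoxy-1-(trimethylsilyloxy)buta-1,3-diene (either geometry at C1=C2) | C=C(OC)C(OC)=C(OC)O[Si](C)(C)C | intermediate
11 | (2S)-4a-bromo-2-(3,4-dimethoxyphenyl)-5,6,7-trimethoxy-5-(trimethylsilyloxy)-2,3,4a,5,8,8a-hexahydro-4H-chromen-4-one (cis-fused; mixture at C4a, C5, C8a) | COc1ccc([C@@H]2CC(=O)C3(Br)C(OC)(O[Si](C)(C)C)C(OC)=C(OC)CC3O2)cc1OC | intermediate (not isolated)
12 | (2S)-4a-bromo-2-(3,4-dimethoxyphenyl)-6,7-dimethoxy-2,3,8,8a-tetrahydro-4H-chromene-4,5(4aH)-dione (mixture at C4a, C8a) | COc1ccc([C@@H]2CC(=O)C3(Br)C(=O)C(OC)=C(OC)CC3O2)cc1OC | intermediate (not isolated)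
13 | (2S)-5-hydroxy-6,7,3',4'-tetramethoxyflavanone | COc1ccc([C@@H]2CC(=O)c3c(cc(OC)c(OC)c3O)O2)cc1OC | intermediate
14 | (2S)-5,6,7,3',4'-pentamethoxyflavanone | COc1ccc([C@@H]2CC(=O)c3c(cc(OC)c(OC)c3OC)O2)cc1OC | target

**Summary**

Total step count: 7. Longest linear sequence: 5 steps (6 → 7 → 9 → 10 → 13 → 14, steps 3 to 7).

Steps most likely to fail:

1. Step 6 (bears the label). The cycloaddition may not proceed because the ring oxygen lowers the electrophilicity of the bromoenone; about 12 kbar in CH2Cl2 at 25 °C would be the first variation. A stepwise Michael addition may stop at an open-chain silyl enol ether or expel O1 from C8a. Loss of HBr from the cis-fused adduct may be slow, so that debromination competes. The fallback uses known chemistry, sets out from 1 and comes back at 14. Claisen–Schmidt condensation of 1 with commercial 1-(6-hydroxy-2,3,4-trimethoxyphenyl)ethan-1-one (CC(=O)c1c(O)cc(OC)c(OC)c1OC; KOH, EtOH, 25 °C) should give (E)-2'-hydroxy-3,4,4',5',6'-pentamethoxychalcone F1. Oxa-Michael cyclization (NaOAc, EtOH, reflux) should then give racemic 5,6,7,3',4'-pentamethoxyflavanone F2. Preparative HPLC on an amylose tris(3,5-dimethylphenylcarbamate) phase would separate 14 from (2R)-5,6,7,3',4'-pentamethoxyflavanone F3, which can be re-equilibrated to F2 through the chalcone with base and recycled.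

2. Step 7. The flavanone may open to the 2'-hydroxychalcone on the basic oxide, with erosion of enantiomeric purity on reclosure, or the hydrogen-bonded hydroxyl may not react. The fallback sets out from 13 and comes back at 14: Mitsunobu etherification with methanol (MeOH, PPh3, DIAD, THF, 0 → 25 °C), which activates the alcohol partner instead of generating a phenoxide and needs neither metal oxide nor added base. It makes no new compound (F0).

3. Step 4. The reaction may stall at ketal 8 or eliminate incompletely to the tetrasubstituted enol ether. The fallback sets out from 7 and comes back at 9: O-alkylation of the potassium enolate (KOtBu, dimethyl sulfate, DMPU, 25 °C), where the hard electrophile, the dissociating solvent and the congested alpha carbon favour O- over C-methylation. It makes no new compound (F0).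

**Further compounds**

F1 | step 6 | (E)-2'-hydroxy-3,4,4',5',6'-pentamethoxychalcone | COc1ccc(/C=C/C(=O)c2c(O)cc(OC)c(OC)c2OC)cc1OC
F2 | step 6 | racemic 5,6,7,3',4'-pentamethoxyflavanone | COc1ccc(C2CC(=O)c3c(cc(OC)c(OC)c3OC)O2)cc1OC
F3 | step 6 | (2R)-5,6,7,3',4'-pentamethoxyflavanone | COc1ccc([C@H]2CC(=O)c3c(cc(OC)c(OC)c3OC)O2)cc1OC
F0 | step 7 | none | none
F0 | step 4 | none | none
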